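**Plan**
- Retrosynthesis: the C18=C19 alkene is cut first, as a C18≡C19 alkyne closed by ring-closing alkyne metathesis. Then the lactone C1–O bond (esterification), C12–C13 (aldol), C23–C24 (Suzuki coupling), C2–C3, C4–C5 and C9–C10 are cut.
- Enabling feature: C18=C19 lies inside the C16–C25 pentaene of the single 28-membered lactone ring (C1–C27 plus O), one vinyl unit from the C15 carbinol. As an alkyne it is closed by an alkylidyne that ignores the C16, C20, C22 and C24 alkenes.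
- Forward: hex-5-en-1-ol gives the C1–C12 methyl ketone (two allylborations, one butanoate aldol). Its enol silane adds to the C13–C18 enynal-derived aldehyde, and 1,3-anti reduction, silylation and auxiliary cleavage give the C1–C18 acid.
- The C19–C28 trienynol (propionate aldol, iodo-olefination, Suzuki coupling) is esterified. The ring then closes, the alkyne is reduced to the E-alkene through trans-hydrosilylation, and fluoride frees the hexol.
- Stereochemistry: C2/C3 and C14/C15 come from Evans syn aldols of boron enolates, and C26/C27 from the chlorotitanium enolate of the same (S)-4-benzyloxazolidinone imide; C5 and C9 come from Ipc allylboranes. C13 is set by chelation control from C14/C15, and C11 by hydroxyl-directed anti reduction from C13.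

Key step: step 30

Remark: locants C1–C28 follow the seco acid (C1 lactone carbonyl, C27 the carbon on the ring oxygen, C28 its methyl). C11 reads R in diol 26 only because O13 is unsilylated there; its spatial arrangement is the same as 11S in 27 and later compounds.

**Route**

Step 1
Reactants: 1 but-2-yn-1-ol
Product: 3 (2E)-hex-2-en-4-ynal, via but-2-ynal 2 (not isolated)
Conditions: MnO2, CH2Cl2, rt; filter; Ph3P=CHCHO, CH2Cl2, rt
Reagents that add atoms: (triphenylphosphoranylidene)acetaldehyde, O=CC=P(c1ccccc1)(c1ccccc1)c1ccccc1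
Why: MnO2 oxidises the propargylic alcohol cleanly and the stabilised formyl ylide should convert the reactive ynal into the E-enal by Wittig olefination.

Step 2
Reactants: 4 (4S)-4-benzyl-3-propanoyl-1,3-oxazolidin-2-one; 3 (2E)-hex-2-en-4-ynal
Product: 6 (4S)-4-benzyl-3-[(2S,3R,4E)-3-hydroxy-2-methyloct-4-en-6-ynoyl]-1,3-oxazolidin-2-one, via dibutylboron Z-enolate 5 (not isolated)
Conditions: Bu2BOTf, Et3N, CH2Cl2, −78 → 0 °C; 3, −78 → 0 °C; pH 7 buffer, MeOH, H2O2, 0 °C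
Reagents that add atoms: none
Why: Evans syn aldol; the Z-boron enolate adds 1,2 to the enal through a Zimmerman–Traxler chair on the face away from the benzyl group, setting the future C14 and C15 centres.

Step 3
Reactants: 6 (4S)-4-benzyl-3-[(2S,3R,4E)-3-hydroxy-2-methyloct-4-en-6-ynoyl]-1,3-oxazolidin-2-one
Product: 7 (2S,3R,4E)-3-hydroxy-N-methoxy-N,2-dimethyloct-4-en-6-ynamide
Conditions: MeNH(OMe)·HCl, AlMe3, THF/CH2Cl2, −20 → 0 °C
Reagents that add atoms: N,O-dimethylhydroxylamine hydrochloride, CNOC.Cl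
Why: Aluminium amide transamination of a β-hydroxy imide (Weinreb amide formation) should release the auxiliary without epimerisation.

Step 4
Reactants: 7 (2S,3R,4E)-3-hydroxy-N-methoxy-N,2-dimethyloct-4-en-6-ynamide
Product: 8 (2S,3R,4E)-3-[(tert-butyldimethylsilyl)oxy]-N-methoxy-N,2-dimethyloct-4-en-6-ynamide
Conditions: TBSOTf, 2,6-lutidine, CH2Cl2, −78 °C
Reagents that add atoms: tert-butyldimethylsilyl trifluoromethanesulfonate, CC(C)(C)[Si](C)(C)OS(=O)(=O)C(F)(F)F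
Why: Silyl triflate silylation of a secondary allylic alcohol is fast and leaves the amide and enyne alone.

Step 5
Reactants: 8 (2S,3R,4E)-3-[(tert-butyldimethylsilyl)oxy]-N-methoxy-N,2-dimethyloct-4-en-6-ynamide
Product: 9 (2S,3R,4E)-3-[(tert-butyldimethylsilyl)oxy]-2-methyloct-4-en-6-ynal
Conditions: iBu2AlH, THF, −78 °C; aq. KNa tartrate
Reagents that add atoms: none
Why: Hydride reduction of the Weinreb amide stops at the chelated tetrahedral intermediate, so the aldehyde should form without over-reduction or loss of the α-centre.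

Step 6
Reactants: 10 hex-5-en-1-ol
Product: 11 hex-5-enal
Conditions: PhI(OAc)2, TEMPO (cat.), CH2Cl2, rt
Reagents that add atoms: none
Why: TEMPO-catalysed oxidation stops at the aldehyde and does not touch the terminal alkene.

Step 7
Reactants: 11 hex-5-enal
Product: 12 (4S)-2-methylnona-1,8-dien-4-ol
Conditions: (+)-Ipc2BOMe [(−)-α-pinene series], CH2=C(CH3)CH2MgCl, Et2O, 0 °C → rt; 11, −78 °C; NaBO3·4H2O, THF/H2O, rt
Reagents that add atoms: 2-methylallylmagnesium chloride, C=C(C)C[Mg]Cl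
Why: Brown asymmetric methallylboration; the chair transition state of the Ipc2B reagent delivers the allyl unit to the Re face of the aldehyde and sets C9 as S.

Step 8
Reactants: 12 (4S)-2-methylnona-1,8-dien-4-ol
Product: 13 tert-butyldimethyl{[(4S)-2-methylnona-1,8-dien-4-yl]oxy}silane
Conditions: TBSCl, imidazole, DMF, rt
Reagents that add atoms: tert-butyldimethylsilyl chloride, CC(C)(C)[Si](C)(C)Cl
Why: Standard silylation of an unhindered secondary alcohol.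

Step 9
Reactants: 13 tert-butyldimethyl{[(4S)-2-methylnona-1,8-dien-4-yl]oxy}silane
Product: 14 (5S)-5-[(tert-butyldimethylsilyl)oxy]-7-oxooctanal
Conditions: O3, CH2Cl2, −78 °C; PPh3, −78 °C → rt
Reagents that add atoms: ozone, [O-][O+]=O
Why: Ozonolysis with reductive work-up cleaves both terminal alkenes at once, giving the C11 methyl ketone from the 1,1-disubstituted alkene and the C5 aldehyde from the vinyl group.

Step 10
Reactants: 14 (5S)-5-[(tert-butyldimethylsilyl)oxy]-7-oxooctanal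
Product: 15 (4S,8S)-4-[(tert-butyldimethylsilyl)oxy]-8-hydroxyundec-10-en-2-one
Conditions: (+)-Ipc2BOMe [(−)-α-pinene series], CH2=CHCH2MgBr, Et2O, 0 °C → rt; 14, −78 °C; NaBO3·4H2O, THF/H2O, rt
Reagents that add atoms: allylmagnesium bromide, C=CC[Mg]Br
Why: Brown asymmetric allylboration; the allylborane reacts with the aldehyde far faster than with the methyl ketone and Re-face addition under reagent control sets C5 as S.

Step 11
Reactants: 15 (4S,8S)-4-[(tert-butyldimethylsilyl)oxy]-8-hydroxyundec-10-en-2-one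
Product: 16 (4S,8S)-4,8-bis[(tert-butyldimethylsilyl)oxy]undec-10-en-2-one
Conditions: TBSCl, imidazole, DMF, rt
Reagents that add atoms: tert-butyldimethylsilyl chloride, CC(C)(C)[Si](C)(C)Cl
Why: Standard silylation; the β-silyloxy ketone is stable to imidazole.

Step 12
Reactants: 16 (4S,8S)-4,8-bis[(tert-butyldimethylsilyl)oxy]undec-10-en-2-one
Product: 17 (3S,7S)-3,7-bis[(tert-butyldimethylsilyl)oxy]-9-oxodecanal
Conditions: O3, CH2Cl2, −78 °C; PPh3, −78 °C → rt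
Reagents that add atoms: ozone, [O-][O+]=O
Why: Ozonolysis of the remaining vinyl group should free the C3 aldehyde; ketone and silyl ethers are inert.

Step 13
Reactants: 18 (4S)-4-benzyl-1,3-oxazolidin-2-one; 19 butanoyl chloride
Product: 20 (4S)-4-benzyl-3-butanoyl-1,3-oxazolidin-2-one
Conditions: nBuLi, THF, −78 °C; 19, −78 → 0 °C
Reagents that add atoms: none
Why: N-Acylation of the lithiated oxazolidinone is the standard entry to the acyl imide.

Step 14
Reactants: 20 (4S)-4-benzyl-3-butanoyl-1,3-oxazolidin-2-one; 17 (3S,7S)-3,7-bis[(tert-butyldimethylsilyl)oxy]-9-oxodecanal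
Product: 22 (4S)-4-benzyl-3-[(2S,3R,5S,9S)-5,9-bis[(tert-butyldimethylsilyl)oxy]-2-ethyl-3-hydroxy-11-oxododecanoyl]-1,3-oxazolidin-2-one, via dibutylboron Z-enolate 21 (not isolated)
Conditions: Bu2BOTf, Et3N, CH2Cl2, −78 → 0 °C; 17, −78 → 0 °C; pH 7 buffer, MeOH, H2O2, 0 °C
Reagents that add atoms: none
Why: Evans syn aldol; the preformed Z-boron enolate attacks the aldehyde in preference to the ketone, and auxiliary control in the chair transition state sets C2 (S) and C3 (R), giving the 3,5-anti relationship irrespective of the C5 silyloxy group.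

Step 15
Reactants: 22 (4S)-4-benzyl-3-[(2S,3R,5S,9S)-5,9-bis[(tert-butyldimethylsilyl)oxy]-2-ethyl-3-hydroxy-11-oxododecanoyl]-1,3-oxazolidin-2-one
Product: 23 (4S)-4-benzyl-3-[(2S,3R,5S,9S)-3,5,9-tris[(tert-butyldimethylsilyl)oxy]-2-ethyl-11-oxododecanoyl]-1,3-oxazolidin-2-one
Conditions: TBSOTf, 2,6-lutidine, CH2Cl2, −78 → 0 °C
Reagents that add atoms: tert-butyldimethylsilyl trifluoromethanesulfonate, CC(C)(C)[Si](C)(C)OS(=O)(=O)C(F)(F)F
Why: The silyl triflate silylates the hindered aldol hydroxyl without retro-aldol cleavage.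

Step 16
Reactants: 23 (4S)-4-benzyl-3-[(2S,3R,5S,9S)-3,5,9-tris[(tert-butyldimethylsilyl)oxy]-2-ethyl-11-oxododecanoyl]-1,3-oxazolidin-2-one
Product: 24 (4S)-4-benzyl-3-[(2S,3R,5S,9S)-3,5,9-tris[(tert-butyldimethylsilyl)oxy]-2-ethyl-11-[(trimethylsilyl)oxy]dodec-11-enoyl]-1,3-oxazolidin-2-one
Conditions: LiN(SiMe3)2, Me3SiCl, Et3N, THF, −78 °C
Reagents that add atoms: chlorotrimethylsilane, C[Si](C)(C)Cl
Why: Kinetic deprotonation with internal silyl quench takes the unhindered methyl protons; the α-branched imide is kinetically non-acidic because allylic strain holds its C2–H bond in the carbonyl plane.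

Step 17
Reactants: 24 (4S)-4-benzyl-3-[(2S,3R,5S,9S)-3,5,9-tris[(tert-butyldimethylsilyl)oxy]-2-ethyl-11-[(trimethylsilyl)oxy]dodec-11-enoyl]-1,3-oxazolidin-2-one; 9 (2S,3R,4E)-3-[(tert-butyldimethylsilyl)oxy]-2-methyloct-4-en-6-ynal
Product: 25 (4S)-4-benzyl-3-[(2S,3R,5S,9S,13R,14R,15R,16E)-3,5,9,15-tetrakis[(tert-butyldimethylsilyl)oxy]-2-ethyl-13-hydroxy-14-methyl-11-oxoicos-16-en-18-ynoyl]-1,3-oxazolidin-2-one
Conditions: Me2AlCl (excess), CH2Cl2, −78 °C
Reagents that add atoms: none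
Why: Chelate-controlled Mukaiyama aldol; Me2AlCl bridges the aldehyde and β-silyloxy oxygens of the syn aldehyde so that the C14 methyl and the C15 substituent lie on one face of the chelate, and the enol silane adds opposite to both, setting C13 as R (13,14-anti and 13,15-anti).

Step 18
Reactants: 25 (4S)-4-benzyl-3-[(2S,3R,5S,9S,13R,14R,15R,16E)-3,5,9,15-tetrakis[(tert-butyldimethylsilyl)oxy]-2-ethyl-13-hydroxy-14-methyl-11-oxoicos-16-en-18-ynoyl]-1,3-oxazolidin-2-one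
Product: 26 (4S)-4-benzyl-3-[(2S,3R,5S,9S,11R,13R,14R,15R,16E)-3,5,9,15-tetrakis[(tert-butyldimethylsilyl)oxy]-2-ethyl-11,13-dihydroxy-14-methylicos-16-en-18-ynoyl]-1,3-oxazolidin-2-one
Conditions: Me4NBH(OAc)3, MeCN/AcOH, −30 °C
Reagents that add atoms: none
Why: Evans–Saksena reduction; the C13 hydroxyl binds the triacetoxyborohydride and delivers hydride intramolecularly through a chair, giving the 11,13-anti diol and thereby the 9,11-syn relationship.

Step 19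
Reactants: 26 (4S)-4-benzyl-3-[(2S,3R,5S,9S,11R,13R,14R,15R,16E)-3,5,9,15-tetrakis[(tert-butyldimethylsilyl)oxy]-2-ethyl-11,13-dihydroxy-14-methylicos-16-en-18-ynoyl]-1,3-oxazolidin-2-one
Product: 27 (4S)-4-benzyl-3-[(2S,3R,5S,9S,11S,13R,14R,15R,16E)-3,5,9,11,13,15-hexakis[(tert-butyldimethylsilyl)oxy]-2-ethyl-14-methylicos-16-en-18-ynoyl]-1,3-oxazolidin-2-one
Conditions: TBSOTf, 2,6-lutidine, CH2Cl2, −78 → 0 °C
Reagents that add atoms: tert-butyldimethylsilyl trifluoromethanesulfonate, CC(C)(C)[Si](C)(C)OS(=O)(=O)C(F)(F)F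
Why: Excess silyl triflate should silylate both secondary hydroxyls, including the hindered C13 one.

Step 20
Reactants: 27 (4S)-4-benzyl-3-[(2S,3R,5S,9S,11S,13R,14R,15R,16E)-3,5,9,11,13,15-hexakis[(tert-butyldimethylsilyl)oxy]-2-ethyl-14-methylicos-16-en-18-ynoyl]-1,3-oxazolidin-2-one
Product: 28 (2S,3R,5S,9S,11S,13R,14R,15R,16E)-3,5,9,11,13,15-hexakis[(tert-butyldimethylsilyl)oxy]-2-ethyl-14-methylicos-16-en-18-ynoic acid
Conditions: LiOH, H2O2, THF/H2O, 0 °C; aq. Na2SO3; aq. HCl to pH 4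
Reagents that add atoms: hydrogen peroxide (as lithium hydroperoxide), OO
Why: Hydroperoxide attacks the exocyclic imide carbonyl selectively (standard oxazolidinone cleavage), so the acid should form without C2 epimerisation or silyl loss.

Step 21
Reactants: 4 (4S)-4-benzyl-3-propanoyl-1,3-oxazolidin-2-one; 29 acetaldehyde
Product: 31 (4S)-4-benzyl-3-[(2S,3R)-3-hydroxy-2-methylbutanoyl]-1,3-oxazolidin-2-one, via chlorotitanium Z-enolate 30 (not isolated)
Conditions: TiCl4, iPr2NEt, CH2Cl2, 0 °C; 29 (excess), −78 → 0 °C; aq. NH4Cl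
Reagents that add atoms: none
Why: Evans syn aldol through the titanium enolate; soft enolisation with TiCl4 and the hindered amine gives the Z-enolate, which adds to the aldehyde through a chair transition state on the face away from the benzyl group and sets the future C26 and C27 centres, with the volatile aldehyde in excess and no oxidative work-up.

Step 22
Reactants: 31 (4S)-4-benzyl-3-[(2S,3R)-3-hydroxy-2-methylbutanoyl]-1,3-oxazolidin-2-one
Product: 32 (2S,3R)-3-hydroxy-N-methoxy-N,2-dimethylbutanamide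
Conditions: MeNH(OMe)·HCl, AlMe3, THF/CH2Cl2, −20 → 0 °C
Reagents that add atoms: N,O-dimethylhydroxylamine hydrochloride, CNOC.Cl
Why: Aluminium amide transamination (Weinreb amide formation) as in step 3.

Step 23
Reactants: 32 (2S,3R)-3-hydroxy-N-methoxy-N,2-dimethylbutanamide
Product: 33 (2S,3R)-3-[(tert-butyldimethylsilyl)oxy]-N-methoxy-N,2-dimethylbutanamide
Conditions: TBSCl, imidazole, DMF, rt
Reagents that add atoms: tert-butyldimethylsilyl chloride, CC(C)(C)[Si](C)(C)Cl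
Why: Standard silylation of a secondary alcohol.

Step 24
Reactants: 33 (2S,3R)-3-[(tert-butyldimethylsilyl)oxy]-N-methoxy-N,2-dimethylbutanamide
Product: 34 (2S,3R)-3-[(tert-butyldimethylsilyl)oxy]-2-methylbutanal
Conditions: iBu2AlH, THF, −78 °C; aq. KNa tartrate
Reagents that add atoms: none
Why: Weinreb amide reduction stops at the aldehyde, as in step 5.

Step 25
Reactants: 34 (2S,3R)-3-[(tert-butyldimethylsilyl)oxy]-2-methylbutanal
Product: 35 tert-butyl{[(2R,3R,4E)-5-iodo-3-methylpent-4-en-2-yl]oxy}dimethylsilane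
Conditions: CHI3, CrCl2, THF, 0 °C → rt
Reagents that add atoms: iodoform, IC(I)I
Why: Takai olefination; the geminal dichromium reagent gives the E-vinyl iodide under near-neutral conditions that spare the α-stereocentre.

Step 26
Reactants: 3 (2E)-hex-2-en-4-ynal
Product: 36 2-[(1E,3E)-hepta-1,3-dien-5-yn-1-yl]-4,4,5,5-tetramethyl-1,3,2-dioxaborolane
Conditions: Cl2CHB(pin), CrCl2, LiI, THF, rt
Reagents that add atoms: 2-(dichloromethyl)-4,4,5,5-tetramethyl-1,3,2-dioxaborolane, ClC(Cl)B1OC(C)(C)C(C)(C)O1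
Why: Takai–Utimoto boryl olefination converts the aldehyde into the E-alkenylboronate with the same E-selectivity as the iodo variant.

Step 27
Reactants: 35 tert-butyl{[(2R,3R,4E)-5-iodo-3-methylpent-4-en-2-yl]oxy}dimethylsilane; 36 2-[(1E,3E)-hepta-1,3-dien-5-yn-1-yl]-4,4,5,5-tetramethyl-1,3,2-dioxaborolane
Product: 37 tert-butyldimethyl{[(2R,3R,4E,6E,8E)-3-methyldodeca-4,6,8-trien-10-yn-2-yl]oxy}silane
Conditions: Pd(dppf)Cl2 (cat.), Cs2CO3, DMF/H2O, rt, dark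
Reagents that add atoms: none
Why: Suzuki–Miyaura coupling joins C23 to C24 with retention of both alkene geometries and leaves the internal alkyne untouched.

Step 28
Reactants: 37 tert-butyldimethyl{[(2R,3R,4E,6E,8E)-3-methyldodeca-4,6,8-trien-10-yn-2-yl]oxy}silane
Product: 38 (2R,3R,4E,6E,8E)-3-methyldodeca-4,6,8-trien-10-yn-2-ol
Conditions: Bu4NF, THF, 0 °C → rt, dark
Reagents that add atoms: none
Why: Fluoride desilylation frees the C27 hydroxyl; the trienyne carries no base-sensitive group.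

Step 29
Reactants: 28 (2S,3R,5S,9S,11S,13R,14R,15R,16E)-3,5,9,11,13,15-hexakis[(tert-butyldimethylsilyl)oxy]-2-ethyl-14-methylicos-16-en-18-ynoic acid; 38 (2R,3R,4E,6E,8E)-3-methyldodeca-4,6,8-trien-10-yn-2-ol
Product: 40 (2R,3R,4E,6E,8E)-3-methyldodeca-4,6,8-trien-10-yn-2-yl (2S,3R,5S,9S,11S,13R,14R,15R,16E)-3,5,9,11,13,15-hexakis[(tert-butyldimethylsilyl)oxy]-2-ethyl-14-methylicos-16-en-18-ynoate, via mixed anhydride 39 (not isolated)
Conditions: 2,4,6-Cl3C6H2COCl, Et3N, toluene, rt; 38, DMAP, toluene, rt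
Reagents that add atoms: none
Why: Yamaguchi esterification; DMAP attacks the less hindered aliphatic carbonyl of the mixed anhydride and the acylpyridinium acylates the hindered secondary alcohol.

Step 30
Reactants: 40 (2R,3R,4E,6E,8E)-3-methyldodeca-4,6,8-trien-10-yn-2-yl (2S,3R,5S,9S,11S,13R,14R,15R,16E)-3,5,9,11,13,15-hexakis[(tert-butyldimethylsilyl)oxy]-2-ethyl-14-methylicos-16-en-18-ynoate
Product: 41 (2S,3R,5S,9S,11S,13R,14R,15R,16E,20E,22E,24E,26R,27R)-3,5,9,11,13,15-hexakis[(tert-butyldimethylsilyl)oxy]-2-ethyl-14,26-dimethyloctacosa-16,20,22,24-tetraen-18-yn-27-olide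
Conditions: [Mo(≡CC6H4-4-OMe)(OSiPh3)3] (20 mol%), 5 Å MS, toluene (2 mM), 80 °C
Reagents that add atoms: none
Why: The molybdenum alkylidyne undergoes [2+2] cycloaddition with one methyl-capped alkyne to a metallacyclobutadiene, cycloreversion expels but-2-yne and leaves the chain bound as a new alkylidyne, and a second cycloaddition and cycloreversion at the other capped alkyne forms C18≡C19. The closest known reaction type is ring-closing alkyne metathesis of 1,3-enyne/alkyne seco esters with triarylsilanolate molybdenum alkylidynes. The single 28-membered ring closes end to end, by macrocyclisation between the terminal C18 and C19 alkyne carbons of the open-chain ester, and the rigid E-enyne and E,E,E-trienyne termini should not strain the forming cycloalkyne. No stereocentre is created and none is touched. The step needs alkyne-over-alkene selectivity, which the alkylidyne provides because it does not engage the C16, C20, C22 and C24 alkenes, the ester or the silyl ethers. It also needs cyclisation over oligomerisation, which high dilution, the methyl caps and capture of but-2-yne on the molecular sieves should secure.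

Step 31
Reactants: 41 (2S,3R,5S,9S,11S,13R,14R,15R,16E,20E,22E,24E,26R,27R)-3,5,9,11,13,15-hexakis[(tert-butyldimethylsilyl)oxy]-2-ethyl-14,26-dimethyloctacosa-16,20,22,24-tetraen-18-yn-27-olide
Product: 42 (2S,3R,5S,9S,11S,13R,14R,15R,16E,18Z,20E,22E,24E,26R,27R)-3,5,9,11,13,15-hexakis[(tert-butyldimethylsilyl)oxy]-2-ethyl-14,26-dimethyl-19-(triethoxysilyl)octacosa-16,18,20,22,24-pentaen-27-olide
Conditions: (EtO)3SiH, [Cp*Ru(MeCN)3]PF6 (cat.), CH2Cl2, 0 °C → rt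
Reagents that add atoms: triethoxysilane, CCO[SiH](OCC)OCC
Why: Ruthenium-catalysed trans-hydrosilylation adds H and Si across the alkyne on opposite faces and does not touch alkenes; the C19-silyl isomer is drawn, and the C18-silyl regioisomer would lead to the same alkene in step 32.

Step 32
Reactants: 42 (2S,3R,5S,9S,11S,13R,14R,15R,16E,18Z,20E,22E,24E,26R,27R)-3,5,9,11,13,15-hexakis[(tert-butyldimethylsilyl)oxy]-2-ethyl-14,26-dimethyl-19-(triethoxysilyl)octacosa-16,18,20,22,24-pentaen-27-olide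
Product: 43 (2S,3R,5S,9S,11S,13R,14R,15R,16E,18E,20E,22E,24E,26R,27R)-3,5,9,11,13,15-hexakis[(tert-butyldimethylsilyl)oxy]-2-ethyl-14,26-dimethyloctacosa-16,18,20,22,24-pentaen-27-olide
Conditions: AgF, THF/MeOH/H2O, rt, dark
Reagents that add atoms: none
Why: Silver fluoride-mediated protodesilylation replaces the C–Si bond by C–H with retention, so the C18=C19 alkene should emerge E and complete the all-E pentaene while the silyl ethers stay on.

Step 33
Reactants: 43 (2S,3R,5S,9S,11S,13R,14R,15R,16E,18E,20E,22E,24E,26R,27R)-3,5,9,11,13,15-hexakis[(tert-butyldimethylsilyl)oxy]-2-ethyl-14,26-dimethyloctacosa-16,18,20,22,24-pentaen-27-olide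
Product: 44 (2S,3R,5S,9S,11S,13R,14R,15R,16E,18E,20E,22E,24E,26R,27R)-2-ethyl-3,5,9,11,13,15-hexahydroxy-14,26-dimethyloctacosa-16,18,20,22,24-pentaen-27-olide (CNP0382847.1)
Conditions: HF·pyridine, excess pyridine, THF, 0 °C → rt, dark
Reagents that add atoms: none
Why: Pyridine-buffered hydrogen fluoride cleaves all six silyl ethers by fluoride-driven desilylation under conditions mild enough to avoid ionising the pentaenyl C15 carbinol or opening the lactone.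

**Compound list**

1 | but-2-yn-1-ol | CC#CCO | starting material
2 | but-2-ynal | CC#CC=O | intermediate (not isolated)
3 | (2E)-hex-2-en-4-ynal | CC#C/C=C/C=O | intermediate
4 | (4S)-4-benzyl-3-propanoyl-1,3-oxazolidin-2-one | O=C1OC[C@H](Cc2ccccc2)N1C(=O)CC | starting material
5 | (4S)-4-benzyl-3-[(1Z)-1-[(dibutylboranyl)oxy]prop-1-en-1-yl]-1,3-oxazolidin-2-one | C/C=C(\OB(CCCC)CCCC)N1[C@@H](Cc2ccccc2)COC1=O | intermediate (not isolated)
6 | (4S)-4-benzyl-3-[(2S,3R,4E)-3-hydroxy-2-methyloct-4-en-6-ynoyl]-1,3-oxazolidin-2-one | O=C1OC[C@H](Cc2ccccc2)N1C(=O)[C@@H](C)[C@H](O)/C=C/C#CC | intermediate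
7 | (2S,3R,4E)-3-hydroxy-N-methoxy-N,2-dimethyloct-4-en-6-ynamide | CON(C)C(=O)[C@@H](C)[C@H](O)/C=C/C#CC | intermediate
8 | (2S,3R,4E)-3-[(tert-butyldimethylsilyl)oxy]-N-methoxy-N,2-dimethyloct-4-en-6-ynamide | CON(C)C(=O)[C@@H](C)[C@H](O[Si](C)(C)C(C)(C)C)/C=C/C#CC | intermediate
9 | (2S,3R,4E)-3-[(tert-butyldimethylsilyl)oxy]-2-methyloct-4-en-6-ynal | O=C[C@@H](C)[C@H](O[Si](C)(C)C(C)(C)C)/C=C/C#CC | intermediate
10 | hex-5-en-1-ol | C=CCCCCO | starting material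
11 | hex-5-enal | C=CCCCC=O | intermediate
12 | (4S)-2-methylnona-1,8-dien-4-ol | C=C(C)C[C@@H](O)CCCC=C | intermediate
13 | tert-butyldimethyl{[(4S)-2-methylnona-1,8-dien-4-yl]oxy}silane | C=C(C)C[C@@H](O[Si](C)(C)C(C)(C)C)CCCC=C | intermediate
14 | (5S)-5-[(tert-butyldimethylsilyl)oxy]-7-oxooctanal | CC(=O)C[C@@H](O[Si](C)(C)C(C)(C)C)CCCC=O | intermediate
15 | (4S,8S)-4-[(tert-butyldimethylsilyl)oxy]-8-hydroxyundec-10-en-2-one | CC(=O)C[C@@H](O[Si](C)(C)C(C)(C)C)CCC[C@H](O)CC=C | intermediate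
16 | (4S,8S)-4,8-bis[(tert-butyldimethylsilyl)oxy]undec-10-en-2-one | CC(=O)C[C@@H](O[Si](C)(C)C(C)(C)C)CCC[C@H](O[Si](C)(C)C(C)(C)C)CC=C | intermediate
17 | (3S,7S)-3,7-bis[(tert-butyldimethylsilyl)oxy]-9-oxodecanal | CC(=O)C[C@@H](O[Si](C)(C)C(C)(C)C)CCC[C@H](O[Si](C)(C)C(C)(C)C)CC=O | intermediate
18 | (4S)-4-benzyl-1,3-oxazolidin-2-one | O=C1OC[C@H](Cc2ccccc2)N1 | starting material
19 | butanoyl chloride | CCCC(Cl)=O | starting material
20 | (4S)-4-benzyl-3-butanoyl-1,3-oxazolidin-2-one | O=C1OC[C@H](Cc2ccccc2)N1C(=O)CCC | intermediate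
21 | (4S)-4-benzyl-3-[(1Z)-1-[(dibutylboranyl)oxy]but-1-en-1-yl]-1,3-oxazolidin-2-one | CC/C=C(\OB(CCCC)CCCC)N1[C@@H](Cc2ccccc2)COC1=O | intermediate (not isolated)
22 | (4S)-4-benzyl-3-[(2S,3R,5S,9S)-5,9-bis[(tert-butyldimethylsilyl)oxy]-2-ethyl-3-hydroxy-11-oxododecanoyl]-1,3-oxazolidin-2-one | O=C1OC[C@H](Cc2ccccc2)N1C(=O)[C@@H](CC)[C@H](O)C[C@@H](O[Si](C)(C)C(C)(C)C)CCC[C@H](O[Si](C)(C)C(C)(C)C)CC(C)=O | intermediate
23 | (4S)-4-benzyl-3-[(2S,3R,5S,9S)-3,5,9-tris[(tert-butyldimethylsilyl)oxy]-2-ethyl-11-oxododecanoyl]-1,3-oxazolidin-2-one | O=C1OC[C@H](Cc2ccccc2)N1C(=O)[C@@H](CC)[C@H](O[Si](C)(C)C(C)(C)C)C[C@@H](O[Si](C)(C)C(C)(C)C)CCC[C@H](O[Si](C)(C)C(C)(C)C)CC(C)=O | intermediate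
24 | (4S)-4-benzyl-3-[(2S,3R,5S,9S)-3,5,9-tris[(tert-butyldimethylsilyl)oxy]-2-ethyl-11-[(trimethylsilyl)oxy]dodec-11-enoyl]-1,3-oxazolidin-2-one | O=C1OC[C@H](Cc2ccccc2)N1C(=O)[C@@H](CC)[C@H](O[Si](C)(C)C(C)(C)C)C[C@@H](O[Si](C)(C)C(C)(C)C)CCC[C@H](O[Si](C)(C)C(C)(C)C)CC(=C)O[Si](C)(C)C | intermediate
25 | (4S)-4-benzyl-3-[(2S,3R,5S,9S,13R,14R,15R,16E)-3,5,9,15-tetrakis[(tert-butyldimethylsilyl)oxy]-2-ethyl-13-hydroxy-14-methyl-11-oxoicos-16-en-18-ynoyl]-1,3-oxazolidin-2-one | O=C1OC[C@H](Cc2ccccc2)N1C(=O)[C@@H](CC)[C@H](O[Si](C)(C)C(C)(C)C)C[C@@H](O[Si](C)(C)C(C)(C)C)CCC[C@H](O[Si](C)(C)C(C)(C)C)CC(=O)C[C@@H](O)[C@@H](C)[C@H](O[Si](C)(C)C(C)(C)C)/C=C/C#CC | intermediate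
26 | (4S)-4-benzyl-3-[(2S,3R,5S,9S,11R,13R,14R,15R,16E)-3,5,9,15-tetrakis[(tert-butyldimethylsilyl)oxy]-2-ethyl-11,13-dihydroxy-14-methylicos-16-en-18-ynoyl]-1,3-oxazolidin-2-one | O=C1OC[C@H](Cc2ccccc2)N1C(=O)[C@@H](CC)[C@H](O[Si](C)(C)C(C)(C)C)C[C@@H](O[Si](C)(C)C(C)(C)C)CCC[C@H](O[Si](C)(C)C(C)(C)C)C[C@H](O)C[C@@H](O)[C@@H](C)[C@H](O[Si](C)(C)C(C)(C)C)/C=C/C#CC | intermediate
27 | (4S)-4-benzyl-3-[(2S,3R,5S,9S,11S,13R,14R,15R,16E)-3,5,9,11,13,15-hexakis[(tert-butyldimethylsilyl)oxy]-2-ethyl-14-methylicos-16-en-18-ynoyl]-1,3-oxazolidin-2-one | O=C1OC[C@H](Cc2ccccc2)N1C(=O)[C@@H](CC)[C@H](O[Si](C)(C)C(C)(C)C)C[C@@H](O[Si](C)(C)C(C)(C)C)CCC[C@H](O[Si](C)(C)C(C)(C)C)C[C@H](O[Si](C)(C)C(C)(C)C)C[C@@H](O[Si](C)(C)C(C)(C)C)[C@@H](C)[C@H](O[Si](C)(C)C(C)(C)C)/C=C/C#CC | intermediate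
28 | (2S,3R,5S,9S,11S,13R,14R,15R,16E)-3,5,9,11,13,15-hexakis[(tert-butyldimethylsilyl)oxy]-2-ethyl-14-methylicos-16-en-18-ynoic acid | OC(=O)[C@@H](CC)[C@H](O[Si](C)(C)C(C)(C)C)C[C@@H](O[Si](C)(C)C(C)(C)C)CCC[C@H](O[Si](C)(C)C(C)(C)C)C[C@H](O[Si](C)(C)C(C)(C)C)C[C@@H](O[Si](C)(C)C(C)(C)C)[C@@H](C)[C@H](O[Si](C)(C)C(C)(C)C)/C=C/C#CC | intermediate
29 | acetaldehyde | CC=O | starting material
30 | (4S)-4-benzyl-3-[(1Z)-1-[(trichlorotitanio)oxy]prop-1-en-1-yl]-1,3-oxazolidin-2-one | C/C=C(\O[Ti](Cl)(Cl)Cl)N1[C@@H](Cc2ccccc2)COC1=O | intermediate (not isolated)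
31 | (4S)-4-benzyl-3-[(2S,3R)-3-hydroxy-2-methylbutanoyl]-1,3-oxazolidin-2-one | O=C1OC[C@H](Cc2ccccc2)N1C(=O)[C@@H](C)[C@@H](C)O | intermediate
32 | (2S,3R)-3-hydroxy-N-methoxy-N,2-dimethylbutanamide | CON(C)C(=O)[C@@H](C)[C@@H](C)O | intermediate
33 | (2S,3R)-3-[(tert-butyldimethylsilyl)oxy]-N-methoxy-N,2-dimethylbutanamide | CON(C)C(=O)[C@@H](C)[C@@H](C)O[Si](C)(C)C(C)(C)C | intermediate
34 | (2S,3R)-3-[(tert-butyldimethylsilyl)oxy]-2-methylbutanal | O=C[C@@H](C)[C@@H](C)O[Si](C)(C)C(C)(C)C | intermediate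
35 | tert-butyl{[(2R,3R,4E)-5-iodo-3-methylpent-4-en-2-yl]oxy}dimethylsilane | I/C=C/[C@@H](C)[C@@H](C)O[Si](C)(C)C(C)(C)C | intermediate
36 | 2-[(1E,3E)-hepta-1,3-dien-5-yn-1-yl]-4,4,5,5-tetramethyl-1,3,2-dioxaborolane | CC#C/C=C/C=C/B1OC(C)(C)C(C)(C)O1 | intermediate
37 | tert-butyldimethyl{[(2R,3R,4E,6E,8E)-3-methyldodeca-4,6,8-trien-10-yn-2-yl]oxy}silane | CC#C/C=C/C=C/C=C/[C@@H](C)[C@@H](C)O[Si](C)(C)C(C)(C)C | intermediate
38 | (2R,3R,4E,6E,8E)-3-methyldodeca-4,6,8-trien-10-yn-2-ol | CC#C/C=C/C=C/C=C/[C@@H](C)[C@@H](C)O | intermediate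
39 | mixed anhydride of acid 28 with 2,4,6-trichlorobenzoic acid | O=C(OC(=O)c1c(Cl)cc(Cl)cc1Cl)[C@@H](CC)[C@H](O[Si](C)(C)C(C)(C)C)C[C@@H](O[Si](C)(C)C(C)(C)C)CCC[C@H](O[Si](C)(C)C(C)(C)C)C[C@H](O[Si](C)(C)C(C)(C)C)C[C@@H](O[Si](C)(C)C(C)(C)C)[C@@H](C)[C@H](O[Si](C)(C)C(C)(C)C)/C=C/C#CC | intermediate (not isolated)
40 | (2R,3R,4E,6E,8E)-3-methyldodeca-4,6,8-trien-10-yn-2-yl (2S,3R,5S,9S,11S,13R,14R,15R,16E)-3,5,9,11,13,15-hexakis[(tert-butyldimethylsilyl)oxy]-2-ethyl-14-methylicos-16-en-18-ynoate | CC#C/C=C/[C@@H](O[Si](C)(C)C(C)(C)C)[C@H](C)[C@H](O[Si](C)(C)C(C)(C)C)C[C@@H](O[Si](C)(C)C(C)(C)C)C[C@@H](O[Si](C)(C)C(C)(C)C)CCC[C@H](O[Si](C)(C)C(C)(C)C)C[C@@H](O[Si](C)(C)C(C)(C)C)[C@H](CC)C(=O)O[C@H](C)[C@H](C)/C=C/C=C/C=C/C#CC | intermediate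
41 | (2S,3R,5S,9S,11S,13R,14R,15R,16E,20E,22E,24E,26R,27R)-3,5,9,11,13,15-hexakis[(tert-butyldimethylsilyl)oxy]-2-ethyl-14,26-dimethyloctacosa-16,20,22,24-tetraen-18-yn-27-olide | CC[C@@H]1C(=O)O[C@H](C)[C@H](C)/C=C/C=C/C=C/C#C/C=C/[C@@H](O[Si](C)(C)C(C)(C)C)[C@H](C)[C@H](O[Si](C)(C)C(C)(C)C)C[C@@H](O[Si](C)(C)C(C)(C)C)C[C@@H](O[Si](C)(C)C(C)(C)C)CCC[C@H](O[Si](C)(C)C(C)(C)C)C[C@H]1O[Si](C)(C)C(C)(C)C | intermediate
42 | (2S,3R,5S,9S,11S,13R,14R,15R,16E,18Z,20E,22E,24E,26R,27R)-3,5,9,11,13,15-hexakis[(tert-butyldimethylsilyl)oxy]-2-ethyl-14,26-dimethyl-19-(triethoxysilyl)octacosa-16,18,20,22,24-pentaen-27-olide | CC[C@@H]1C(=O)O[C@H](C)[C@H](C)/C=C/C=C/C=C/C([Si](OCC)(OCC)OCC)=C/C=C/[C@@H](O[Si](C)(C)C(C)(C)C)[C@H](C)[C@H](O[Si](C)(C)C(C)(C)C)C[C@@H](O[Si](C)(C)C(C)(C)C)C[C@@H](O[Si](C)(C)C(C)(C)C)CCC[C@H](O[Si](C)(C)C(C)(C)C)C[C@H]1O[Si](C)(C)C(C)(C)C | intermediate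
43 | (2S,3R,5S,9S,11S,13R,14R,15R,16E,18E,20E,22E,24E,26R,27R)-3,5,9,11,13,15-hexakis[(tert-butyldimethylsilyl)oxy]-2-ethyl-14,26-dimethyloctacosa-16,18,20,22,24-pentaen-27-olide | CC[C@@H]1C(=O)O[C@H](C)[C@H](C)/C=C/C=C/C=C/C=C/C=C/[C@@H](O[Si](C)(C)C(C)(C)C)[C@H](C)[C@H](O[Si](C)(C)C(C)(C)C)C[C@@H](O[Si](C)(C)C(C)(C)C)C[C@@H](O[Si](C)(C)C(C)(C)C)CCC[C@H](O[Si](C)(C)C(C)(C)C)C[C@H]1O[Si](C)(C)C(C)(C)C | intermediate
44 | (2S,3R,5S,9S,11S,13R,14R,15R,16E,18E,20E,22E,24E,26R,27R)-2-ethyl-3,5,9,11,13,15-hexahydroxy-14,26-dimethyloctacosa-16,18,20,22,24-pentaen-27-olide (CNP0382847.1) | CC[C@@H]1C(=O)O[C@H](C)[C@H](C)/C=C/C=C/C=C/C=C/C=C/[C@@H](O)[C@H](C)[C@H](O)C[C@@H](O)C[C@@H](O)CCC[C@H](O)C[C@H]1O | target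

**Step count and risks**

Total step count: 33. Longest linear sequence: 19 steps (steps 6–12, 14–20 and 29–33).

Steps most likely to fail:

1. Step 17 (poor facial selectivity at C13). If the aluminium centre does not chelate the silyl ether, the Felkin adduct would intrude. The fallback carries the C15 oxygen as a strongly chelating benzylic ether and exchanges it later. It sets out from 7: etherification with 4-methoxybenzyl trichloroacetimidate and catalytic Sc(OTf)3 gives the 4-methoxybenzyl ether amide F1, and iBu2AlH reduction gives the 4-methoxybenzyl ether aldehyde F2. Addition of enol silane 24 under Me2AlCl gives the chelation adduct F3, Me4NBH(OAc)3 reduction the 11,13-anti diol F4 and TBSOTf the pentakis-silyl ether F5. DDQ in buffered CH2Cl2/H2O then frees the C15 alcohol F6, and TBSOTf silylation returns to 27.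

2. Step 31 (catalyst sequestration by the polyene, or hydrosilylation at the wrong site). The fallback replaces trans-addition by cis-reduction and equilibration. It sets out from 41: zinc activated with Cu(OAc)2 and AgNO3 in MeOH/H2O/THF reduces the alkyne to the 18Z pentaene F7, and catalytic iodine in CH2Cl2 under ambient light isomerises it to the all-E pentaene 43.

3. Step 33 (incomplete desilylation before the pentaenyl carbinol ionises or the lactone migrates). The fallback changes the order so that fluoride meets the more robust enyne–triene. It sets out from 41: HF·pyridine in buffered THF gives the 18,19-didehydro hexol F8, trans-hydrosilylation with (EtO)3SiH and [Cp*Ru(MeCN)3]PF6 gives the alkenylsilane hexol F9, and AgF protodesilylation arrives directly at 44.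

**Further compounds**

F1 | step 17 | (2S,3R,4E)-N-methoxy-3-[(4-methoxybenzyl)oxy]-N,2-dimethyloct-4-en-6-ynamide | CON(C)C(=O)[C@@H](C)[C@H](OCc1ccc(OC)cc1)/C=C/C#CC
F2 | step 17 | (2S,3R,4E)-3-[(4-methoxybenzyl)oxy]-2-methyloct-4-en-6-ynal | O=C[C@@H](C)[C@H](OCc1ccc(OC)cc1)/C=C/C#CC
F3 | step 17 | C15 4-methoxybenzyl ether analogue of 25 (3,5,9-tris-silyl 13-hydroxy-11-oxo imide) | O=C1OC[C@H](Cc2ccccc2)N1C(=O)[C@@H](CC)[C@H](O[Si](C)(C)C(C)(C)C)C[C@@H](O[Si](C)(C)C(C)(C)C)CCC[C@H](O[Si](C)(C)C(C)(C)C)CC(=O)C[C@@H](O)[C@@H](C)[C@H](OCc2ccc(OC)cc2)/C=C/C#CC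
F4 | step 17 | C15 4-methoxybenzyl ether analogue of 26 (3,5,9-tris-silyl 11,13-anti diol imide) | O=C1OC[C@H](Cc2ccccc2)N1C(=O)[C@@H](CC)[C@H](O[Si](C)(C)C(C)(C)C)C[C@@H](O[Si](C)(C)C(C)(C)C)CCC[C@H](O[Si](C)(C)C(C)(C)C)C[C@H](O)C[C@@H](O)[C@@H](C)[C@H](OCc2ccc(OC)cc2)/C=C/C#CC
F5 | step 17 | C15 4-methoxybenzyl ether analogue of 27 (3,5,9,11,13-pentakis-silyl imide) | O=C1OC[C@H](Cc2ccccc2)N1C(=O)[C@@H](CC)[C@H](O[Si](C)(C)C(C)(C)C)C[C@@H](O[Si](C)(C)C(C)(C)C)CCC[C@H](O[Si](C)(C)C(C)(C)C)C[C@H](O[Si](C)(C)C(C)(C)C)C[C@@H](O[Si](C)(C)C(C)(C)C)[C@@H](C)[C@H](OCc2ccc(OC)cc2)/C=C/C#CC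
F6 | step 17 | C15 alcohol analogue of 27 (3,5,9,11,13-pentakis-silyl 15-hydroxy imide) | O=C1OC[C@H](Cc2ccccc2)N1C(=O)[C@@H](CC)[C@H](O[Si](C)(C)C(C)(C)C)C[C@@H](O[Si](C)(C)C(C)(C)C)CCC[C@H](O[Si](C)(C)C(C)(C)C)C[C@H](O[Si](C)(C)C(C)(C)C)C[C@@H](O[Si](C)(C)C(C)(C)C)[C@@H](C)[C@H](O)/C=C/C#CC
F7 | step 31 | 18Z isomer of 43 (16E,18Z,20E,22E,24E hexakis-silyl pentaene macrolactone) | CC[C@@H]1C(=O)O[C@H](C)[C@H](C)/C=C/C=C/C=C/C=C\C=C\[C@@H](O[Si](C)(C)C(C)(C)C)[C@H](C)[C@H](O[Si](C)(C)C(C)(C)C)C[C@@H](O[Si](C)(C)C(C)(C)C)C[C@@H](O[Si](C)(C)C(C)(C)C)CCC[C@H](O[Si](C)(C)C(C)(C)C)C[C@H]1O[Si](C)(C)C(C)(C)C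
F8 | step 33 | (2S,3R,5S,9S,11S,13R,14R,15R,16E,20E,22E,24E,26R,27R)-2-ethyl-3,5,9,11,13,15-hexahydroxy-14,26-dimethyloctacosa-16,20,22,24-tetraen-18-yn-27-olide | CC[C@@H]1C(=O)O[C@H](C)[C@H](C)/C=C/C=C/C=C/C#C/C=C/[C@@H](O)[C@H](C)[C@H](O)C[C@@H](O)C[C@@H](O)CCC[C@H](O)C[C@H]1O
F9 | step 33 | 19-(triethoxysilyl) derivative of 44 (16E,18Z,20E,22E,24E alkenylsilane hexol) | CC[C@@H]1C(=O)O[C@H](C)[C@H](C)/C=C/C=C/C=C/C([Si](OCC)(OCC)OCC)=C/C=C/[C@@H](O)[C@H](C)[C@H](O)C[C@@H](O)C[C@@H](O)CCC[C@H](O)C[C@H]1O
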